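## Structural features

The target contains three guaiacyl-type arene units. A 7-methoxybenzofuran with a 3-hydroxypropyl chain at C5 is bonded through its C2 to C5 of a 7-methoxy-2,3-dihydrobenzofuran. The dihydrofuran ring (O1, C2, C3, C3a, C7a) carries a 4-hydroxy-3-methoxyphenyl group at C2 and a CH2OH group at C3. C2 and C3 are the only stereocentres; they are adjacent and trans, (2S,3R). The fragile sites are these:

- the free phenol para to the benzylic C2–O1 bond, because ionisation of that bond towards a quinone methide would scramble C2;
- the electron-rich C2=C3 bond of the benzofuran, which is sensitive to oxidants and electrophiles;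
- at the ester oxidation level, the acidic C3–H, whose enolate can expel O1.

The real difficulty is the absolute and relative configuration of the C2/C3 pair on an easily ionised benzylic ether; the aryl–benzofuran connectivity is routine alkyne chemistry. The key step uses the fact that O1–C2–C3–C3a is the pyranone ring of a flavanone with its carbonyl carbon pushed out: C3a is the ring A carbon that moved onto C3, and the CH2OH carbon is the former C4. One stereocentre (flavanone C2) can therefore control both.

## Logic of the disconnections

**19 to 18.** No skeletal bond is cut. The two primary alcohols and the phenol are traced back to two methyl esters and an aryl pivalate, so that one hydride step finishes the synthesis. The gain is that every polar group is masked and non-nucleophilic in 18. The demand is that hydride reduces the C3 ester faster than C3 is deprotonated.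

**18 to 14.** The C3–C3a bond is cut and C3a is reattached to the ester carbon, a retro 1,2-shift that expands the five-membered ring to a six-membered ring with a C4 carbonyl. This is the place to cut because C3 becomes a CH2 group and the trans pair collapses to the single stereocentre C2. The gain is one stereocentre fewer and a substrate class open to catalytic asymmetric conjugate addition. The forward step must make ring A migrate in preference to ring B, must direct the oxidant to the enol ether and not to the benzofuran, and must not ionise C2–O1.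

**14 to 10 and 13.** The C2–aryl bond is cut. This removes the last stereocentre and splits off the guaiacyl unit, leaving a flat chromone. The forward step needs ligand control of the enone face and base-free conditions, so that the product does not racemise by retro-oxa-Michael opening. It is placed after every amine-mediated step for the same reason.

**13 to 12 to 11.** Only B–O and O–acyl bonds change. The phenol is acylated at the stage of the boron reagent, so that no free phenol ever meets the oxidant of the key step. The pinacol ester is opened to the boronic acid because that is the species that transmetalates readily to cationic divalent palladium. The demand is a deprotection of boron that leaves the aryl ester alone.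

**10 to 6 and 8.** The benzofuran bonds C3–C3a and O1–C2 are cut, giving a terminal alkyne and an ortho-iodophenol. Both halves then come from simple phenols, and the substitution pattern of the benzofuran is fixed by the iodination site. The forward step must couple and cyclise without opening the chromone.

**6 to 5 to 4.** The bond between chromone C6 and the alkyne carbon is cut back to an aryl bromide and ethynyltrimethylsilane. The demand is non-nucleophilic coupling and desilylation conditions, since the chromone is base-sensitive.

**4 to 2 to 1.** O1–C2 and C2–C3 of the pyranone are cut, with C2 supplied as a one-carbon amide acetal, and then the C–Br bond. Bromination must go para to the phenol, which the blocked ortho positions ensure.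

**8 to 7.** The C–I bond is cut. Iodination must go ortho to the phenol, the only open activated position.

## Other disconnections considered

**Alternative 1:** Dötz benzannulation of the benzofuran benzene ring.
- **Cut:** three bonds of the benzene ring of the benzofuran (C7–C6, C5–C4, C4–C3a). What remains is a furan that already carries the complete, silyl-protected dihydrobenzofuran.
- **Forward key step:** the pentacarbonylchromium methoxy(furyl)carbene complex A2 would be heated with the silyl-protected pentynol A3. Alkyne insertion, CO insertion and electrocyclisation would give the 4-hydroxy-7-methoxybenzofuran A1.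
- **In favour:** the substitution pattern follows from the mechanism, with the alkyne substituent next to the new phenol carbon and the methoxy group para to it. Three C–C bonds form in one thermal, neutral step that would not disturb C2 or C3.
- **Against:** A1 has a C4 hydroxyl that the target lacks, so triflation and reductive C–O cleavage must follow. A1 is a hydroquinone monoether and oxidises easily when chromium is removed. Cr(CO)6 is needed in stoichiometric amount. The plan does not address the two stereocentres, which must already be present in A2.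
- **Comparison:** structurally, this plan uses its key step on the achiral half, while the chosen plan uses it on the stereochemical core. Mechanistically it is the equal of the chosen plan in regiochemical security, and it is the better in that no oxidant meets the electron-rich benzofuran. In step economy it is the weaker, because of the deoxygenation steps, the carbene preparation and an unsolved synthesis of the chiral furan partner.

**Alternative 2:** quinone methide and chiral sulfonium ylide (4+1) annulation.
- **Cut:** O1–C2 and C2–C3 of the dihydrofuran, so that C2 arrives as a one-carbon ylide unit.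
- **Forward key step:** base would eliminate sulfinate from the phenolic sulfone A5 to give the ortho-quinone methide A7, and would deprotonate the chiral benzylsulfonium salt A6 (whichever enantiomer leads to the 2S,3R series) to the ylide A8. Addition of the ylide carbon to the methide carbon and displacement of the sulfide by the phenoxide would give A4.
- **In favour:** both ring bonds and both stereocentres form in one convergent step. The trans geometry follows from the anti betaine. The C3 side-chain carbon is already at the alcohol level, so only desilylation remains. No oxidant or strong acid is used.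
- **Against:** A7 has hydrogens next to the methide carbon and a β-silyloxy group, so a 1,5-hydrogen shift or elimination can compete with trapping. The absolute configuration depends on a stoichiometric chiral sulfide and on irreversible betaine formation, which is least secure for an electron-rich, semi-stabilised ylide such as A8. A5 needs several steps of ortho-functionalisation on a phenol that already carries the benzofuran.
- **Comparison:** this plan is the better in convergence and in setting both centres at once, where the chosen plan needs two events. It is the equal in the number of steps after the key step (one). The chosen plan is judged more predictable: a catalytic addition to a rigid chromone for absolute control, and a stereospecific shift backed by a thermodynamic preference for relative control. Overall step counts should be similar.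

**Alternative 3:** ketone C-arylation and enolate O-arylation.
- **Cut:** C3–C3a and O1–C7a of the benzofuran, so that the furan oxygen is the oxygen of a methyl ketone.
- **Forward key step:** Pd2(dba)3, Xantphos and K3PO4 would arylate the enolate of the acetyl compound A10 at the iodide of the iodo triflate A11, giving the α-aryl ketone A12. Intramolecular O-arylation of its enolate at the triflate would close the furan and give A9.
- **In favour:** the plan is convergent and uses the same ortho-iodinated arene as the chosen plan. No terminal alkyne has to be installed and unmasked, which saves two steps on that fragment and avoids alkyne homocoupling.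
- **Against:** C–O bond formation from a palladium enolate at an aryl triflate is the weak point, since S–O cleavage by phosphate would return a phenol. A12 is more acidic than A10 and can be arylated a second time. The conditions are hot and basic. A10 must already contain both stereocentres, for which this cut offers nothing.
- **Comparison:** the two plans differ only in which C–O bond of the benzofuran is formed (O1–C7a here, O1–C2 in the chosen plan). The chosen closure is an addition without a leaving group and runs with an amine base at moderate temperature. For the benzofuran alone, alternative 3 is the better in step economy. Over the whole molecule it is not shorter, because the stereochemical core still has to be built.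

Key step: step 10

Assumption: (R)-t-BuPyOx is taken to deliver the aryl group to the chromone face that gives (S)-C2, the mirror image of the facial sense of the (S)-ligand with 3-substituted cyclohexenones after the CIP priorities are transposed to the chromone; if the sense proves to be the reverse, the other ligand enantiomer is used with no other change.

## Route

Step 1
Reactants: 1 2'-hydroxy-3'-methoxyacetophenone
Product: 2 5'-bromo-2'-hydroxy-3'-methoxyacetophenone
Conditions: NBS, MeCN, 0 °C to rt
Reagents that add atoms: N-bromosuccinimide, BrN1C(=O)CCC1=O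
Why: Electrophilic aromatic bromination; the phenol is the dominant director and both of its ortho positions are occupied (acetyl and OMe), so bromine should enter para to OH, which is also meta to the acetyl group.

Step 2
Reactants: 2 5'-bromo-2'-hydroxy-3'-methoxyacetophenone
Product: 4 6-bromo-8-methoxy-4H-chromen-4-one, via enaminone 3 (not isolated)
Conditions: Me2NCH(OMe)2, toluene, 100 °C; then conc. HCl, CH2Cl2, 40 °C
Reagents that add atoms: N,N-dimethylformamide dimethyl acetal, COC(OC)N(C)C
Why: Condensation of the methyl ketone with the amide acetal gives the enaminone, and acid then drives 6-endo addition of the phenol oxygen to the β-carbon with loss of dimethylamine (enaminone route to chromones); chromone C2 comes from the acetal carbon.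

Step 3
Reactants: 4 6-bromo-8-methoxy-4H-chromen-4-one
Product: 5 8-methoxy-6-[(trimethylsilyl)ethynyl]-4H-chromen-4-one
Conditions: ethynyltrimethylsilane, PdCl2(PPh3)2 (cat.), CuI (cat.), Et3N, THF, 65 °C
Reagents that add atoms: ethynyltrimethylsilane, C#C[Si](C)(C)C
Why: Sonogashira coupling of an aryl bromide; a tertiary amine is used because primary and secondary amines add to C2 of chromones and open the pyranone.

Step 4
Reactants: 5 8-methoxy-6-[(trimethylsilyl)ethynyl]-4H-chromen-4-one
Product: 6 6-ethynyl-8-methoxy-4H-chromen-4-one
Conditions: Bu4NF, AcOH, THF, 0 °C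
Reagents that add atoms: none
Why: Fluoride-induced protodesilylation of the alkynylsilane; buffering with acetic acid keeps the medium non-basic so that the chromone ring is not opened.

Step 5
Reactants: 7 methyl 3-(4-hydroxy-3-methoxyphenyl)propanoate
Product: 8 methyl 3-(4-hydroxy-3-iodo-5-methoxyphenyl)propanoate
Conditions: NIS, TsOH·H2O (cat.), MeCN, 0 °C to rt
Reagents that add atoms: N-iodosuccinimide, IN1C(=O)CCC1=O
Why: Electrophilic aromatic iodination; para to OH is blocked by the side chain and one ortho position by OMe, so iodine should enter the remaining ortho position, which is the one needed for the annulation.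

Step 6
Reactants: 6 6-ethynyl-8-methoxy-4H-chromen-4-one; 8 methyl 3-(4-hydroxy-3-iodo-5-methoxyphenyl)propanoate
Product: 10 methyl 3-[7-methoxy-2-(8-methoxy-4-oxo-4H-chromen-6-yl)benzofuran-5-yl]propanoate, via alkynylphenol 9 (not isolated)
Conditions: PdCl2(PPh3)2 (cat.), CuI (cat.), Et3N, DMF, 70 °C, degassed
Reagents that add atoms: none
Why: Sonogashira coupling at the aryl iodide forms the C3–C3a bond of the benzofuran, and the ortho phenol then adds 5-endo-dig to the metal-activated alkyne to form O1–C2 (coupling–cycloisomerisation benzofuran synthesis of the Castro–Stephens type); no stereocentre is formed.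

Step 7
Reactants: 11 4-hydroxy-3-methoxyphenylboronic acid pinacol ester
Product: 12 2-methoxy-4-(4,4,5,5-tetramethyl-1,3,2-dioxaborolan-2-yl)phenyl pivalate
Conditions: PivCl, Et3N, DMAP (cat.), CH2Cl2, 0 °C to rt
Reagents that add atoms: pivaloyl chloride, CC(C)(C)C(Cl)=O
Why: DMAP-catalysed O-acylation of the phenol; the pivalate shields the phenol from the oxidant of step 10, lowers the migratory aptitude of ring B and is hindered enough to survive acidic methanol.

Step 8
Reactants: 12 2-methoxy-4-(4,4,5,5-tetramethyl-1,3,2-dioxaborolan-2-yl)phenyl pivalate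
Product: 13 [3-methoxy-4-(pivaloyloxy)phenyl]boronic acid
Conditions: NaIO4, NH4OAc, acetone/H2O, rt
Reagents that add atoms: water, O
Why: Periodate cleaves the pinacol released in the hydrolysis equilibrium and so drives the boronate to the free boronic acid, which transmetalates to cationic divalent palladium far more readily than the pinacol ester; the aryl pivalate is inert to these conditions.

Step 9
Reactants: 10 methyl 3-[7-methoxy-2-(8-methoxy-4-oxo-4H-chromen-6-yl)benzofuran-5-yl]propanoate; 13 [3-methoxy-4-(pivaloyloxy)phenyl]boronic acid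
Product: 14 methyl 3-[7-methoxy-2-[(2S)-8-methoxy-2-[3-methoxy-4-(pivaloyloxy)phenyl]-4-oxochroman-6-yl]benzofuran-5-yl]propanoate
Conditions: Pd(OCOCF3)2 (5 mol %), (R)-t-BuPyOx (6 mol %), NH4PF6 (30 mol %), H2O (5 equiv), ClCH2CH2Cl, 60 °C
Reagents that add atoms: none
Why: Asymmetric conjugate addition of an arylboronic acid to a chromone under divalent palladium catalysis: transmetalation, enantio-determining insertion of the C2=C3 bond into the aryl–palladium bond inside the pyridine-oxazoline pocket, then protonolysis of the palladium enolate by water; the ligand sets C2 as (S), and the absence of base avoids racemisation by retro-oxa-Michael opening.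

Step 10
Reactants: 14 methyl 3-[7-methoxy-2-[(2S)-8-methoxy-2-[3-methoxy-4-(pivaloyloxy)phenyl]-4-oxochroman-6-yl]benzofuran-5-yl]propanoate
Product: 18 methyl (2S,3S)-7-methoxy-5-[7-methoxy-5-(3-methoxy-3-oxopropyl)benzofuran-2-yl]-2-[3-methoxy-4-(pivaloyloxy)phenyl]-2,3-dihydrobenzofuran-3-carboxylate, via enol ether 15 (not isolated), via iodanyl ketal 16 (not isolated), via orthoester 17 (not isolated)
Conditions: HC(OMe)3, conc. H2SO4 (cat.), rt; then PhI(OAc)2 (1.2 equiv), 0 °C to rt; aq. NaHCO3 work-up
Reagents that add atoms: trimethyl orthoformate, COC(OC)OC; water, O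
Why: Acid and orthoformate convert the C4 ketone into the methyl enol ether 15, whose C3 attacks the acid-activated trivalent iodine reagent on the face anti to the C2 aryl group, and methanol captures the oxocarbenium ion to give the trans C3-iodanyl dimethyl ketal 16. The C4–C4a bond, antiperiplanar to the equatorial C3–I bond, then migrates from C4 to C3 with loss of PhI and inversion at C3, which forms the C3–C3a bond and a dimethoxycarbenium ion that methanol traps as orthoester 17, hydrolysed to the methyl ester on work-up. The closest known reaction type is the oxidative ring contraction of flavanones to methyl trans-2-aryl-2,3-dihydrobenzofuran-3-carboxylates by trivalent iodine or trivalent thallium reagents in trimethyl orthoformate, a semipinacol-type 1,2-aryl shift. The dihydrofuran ring is closed by this 1,2-shift contraction of the six-membered pyranone (six to five) and not by a cyclisation, the former carbonyl carbon becoming exocyclic. The new stereocentre C3 is controlled by the existing C2 centre: anti iodination followed by invertive migration places the ester carbon trans to the aryl group, the epimerisable α-aryl ester converges on the same trans isomer thermodynamically, and C2 itself is not touched. The step needs migration of ring A (C4a, ortho to O1 and electron-rich) in preference to ring B migration (isoflavone) or plain dehydrogenation (flavone); the pivaloyloxy group and the meta OMe make ring B a poor migrating group and disfavour ionisation of C2–O1. Forming 15 before a small excess of oxidant is added keeps the reagent from attacking the electron-rich benzofuran.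

Step 11
Reactants: 18 methyl (2S,3S)-7-methoxy-5-[7-methoxy-5-(3-methoxy-3-oxopropyl)benzofuran-2-yl]-2-[3-methoxy-4-(pivaloyloxy)phenyl]-2,3-dihydrobenzofuran-3-carboxylate
Product: 19 4-[(2S,3R)-3-(hydroxymethyl)-5-[5-(3-hydroxypropyl)-7-methoxybenzofuran-2-yl]-7-methoxy-2,3-dihydrobenzofuran-2-yl]-2-methoxyphenol
Conditions: LiAlH4 (excess), THF, 0 °C to rt; aq. KNaC4H4O6 work-up
Reagents that add atoms: none
Why: Hydride reduction of both methyl esters to primary alcohols and reductive cleavage of the aryl pivalate in one operation; no bond to C2 or C3 is broken, and the C3 descriptor changes from S to R only because CH2OH ranks below C2 whereas CO2Me ranks above it.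

## Compound list

1 | 2'-hydroxy-3'-methoxyacetophenone | CC(=O)c1cccc(OC)c1O | starting material
2 | 5'-bromo-2'-hydroxy-3'-methoxyacetophenone | CC(=O)c1cc(Br)cc(OC)c1O | intermediate
3 | (E)-1-(5-bromo-2-hydroxy-3-methoxyphenyl)-3-(dimethylamino)prop-2-en-1-one | CN(C)/C=C/C(=O)c1cc(Br)cc(OC)c1O | intermediate
4 | 6-bromo-8-methoxy-4H-chromen-4-one | O=c1ccoc2c(OC)cc(Br)cc12 | intermediate
5 | 8-methoxy-6-[(trimethylsilyl)ethynyl]-4H-chromen-4-one | C[Si](C)(C)C#Cc1cc(OC)c2occc(=O)c2c1 | intermediate
6 | 6-ethynyl-8-methoxy-4H-chromen-4-one | C#Cc1cc(OC)c2occc(=O)c2c1 | intermediate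
7 | methyl 3-(4-hydroxy-3-methoxyphenyl)propanoate | COC(=O)CCc1ccc(O)c(OC)c1 | starting material
8 | methyl 3-(4-hydroxy-3-iodo-5-methoxyphenyl)propanoate | COC(=O)CCc1cc(I)c(O)c(OC)c1 | intermediate
9 | methyl 3-[4-hydroxy-3-methoxy-5-[(8-methoxy-4-oxo-4H-chromen-6-yl)ethynyl]phenyl]propanoate | COC(=O)CCc1cc(OC)c(O)c(C#Cc2cc(OC)c3occc(=O)c3c2)c1 | intermediate
10 | methyl 3-[7-methoxy-2-(8-methoxy-4-oxo-4H-chromen-6-yl)benzofuran-5-yl]propanoate | COC(=O)CCc1cc(OC)c2oc(-c3cc(OC)c4occc(=O)c4c3)cc2c1 | intermediate
11 | 4-hydroxy-3-methoxyphenylboronic acid pinacol ester | COc1cc(B2OC(C)(C)C(C)(C)O2)ccc1O | starting material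
12 | 2-methoxy-4-(4,4,5,5-tetramethyl-1,3,2-dioxaborolan-2-yl)phenyl pivalate | COc1cc(B2OC(C)(C)C(C)(C)O2)ccc1OC(=O)C(C)(C)C | intermediate
13 | [3-methoxy-4-(pivaloyloxy)phenyl]boronic acid | COc1cc(B(O)O)ccc1OC(=O)C(C)(C)C | intermediate
14 | methyl 3-[7-methoxy-2-[(2S)-8-methoxy-2-[3-methoxy-4-(pivaloyloxy)phenyl]-4-oxochroman-6-yl]benzofuran-5-yl]propanoate | COc1cc([C@@H]2CC(=O)c3cc(-c4cc5cc(CCC(=O)OC)cc(OC)c5o4)cc(OC)c3O2)ccc1OC(=O)C(C)(C)C | intermediate
15 | methyl 3-[2-[(2S)-4,8-dimethoxy-2-[3-methoxy-4-(pivaloyloxy)phenyl]-2H-chromen-6-yl]-7-methoxybenzofuran-5-yl]propanoate | COc1cc([C@@H]2C=C(OC)c3cc(-c4cc5cc(CCC(=O)OC)cc(OC)c5o4)cc(OC)c3O2)ccc1OC(=O)C(C)(C)C | intermediate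
16 | methyl 3-[2-[(2R,3R)-3-[acetoxy(phenyl)-λ3-iodanyl]-4,4,8-trimethoxy-2-[3-methoxy-4-(pivaloyloxy)phenyl]chroman-6-yl]-7-methoxybenzofuran-5-yl]propanoate (iodine trans to the C2 aryl group; C2 geometry as in 14, descriptor changed by the iodine at C3) | COc1cc([C@@H]2[C@@H](I(OC(C)=O)c3ccccc3)C(OC)(OC)c3cc(-c4cc5cc(CCC(=O)OC)cc(OC)c5o4)cc(OC)c3O2)ccc1OC(=O)C(C)(C)C | intermediate
17 | methyl 3-[7-methoxy-2-[(2S,3S)-7-methoxy-2-[3-methoxy-4-(pivaloyloxy)phenyl]-3-(trimethoxymethyl)-2,3-dihydrobenzofuran-5-yl]benzofuran-5-yl]propanoate | COc1cc([C@H]2Oc3c(OC)cc(-c4cc5cc(CCC(=O)OC)cc(OC)c5o4)cc3[C@@H]2C(OC)(OC)OC)ccc1OC(=O)C(C)(C)C | intermediate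
18 | methyl (2S,3S)-7-methoxy-5-[7-methoxy-5-(3-methoxy-3-oxopropyl)benzofuran-2-yl]-2-[3-methoxy-4-(pivaloyloxy)phenyl]-2,3-dihydrobenzofuran-3-carboxylate (trans) | COc1cc([C@H]2Oc3c(OC)cc(-c4cc5cc(CCC(=O)OC)cc(OC)c5o4)cc3[C@@H]2C(=O)OC)ccc1OC(=O)C(C)(C)C | intermediate
19 | 4-[(2S,3R)-3-(hydroxymethyl)-5-[5-(3-hydroxypropyl)-7-methoxybenzofuran-2-yl]-7-methoxy-2,3-dihydrobenzofuran-2-yl]-2-methoxyphenol (trans) | COc1cc([C@H]2Oc3c(OC)cc(-c4cc5cc(CCCO)cc(OC)c5o4)cc3[C@@H]2CO)ccc1O | target

## Step count and least certain steps

Total step count: 11. Longest linear sequence: 8 steps (steps 1, 2, 3, 4, 6, 9, 10 and 11, from 1 to 19).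

**Step 10 (key step).** The most likely failure is attack of the trivalent iodine electrophile on the electron-rich C2=C3 bond of the benzofuran in competition with the iodination of the enol ether, because both are activated π-systems and the oxidant is used under strong acid. Secondary risks are migration of ring B or dehydrogenation, and acid-induced opening at C2 with loss of enantiopurity. Fallback: the contraction is moved ahead of the benzofuran construction. Setting out from 4 and 13, the conditions of step 9 should give (2S)-6-bromo-8-methoxy-2-[3-methoxy-4-(pivaloyloxy)phenyl]chroman-4-one F1. The PhI(OAc)2/H2SO4/HC(OMe)3 contraction on this simple substrate, which has no oxidisable heteroarene, should give methyl (2S,3S)-5-bromo-7-methoxy-2-[3-methoxy-4-(pivaloyloxy)phenyl]-2,3-dihydrobenzofuran-3-carboxylate F2. Sonogashira coupling with ethynyltrimethylsilane (PdCl2(PPh3)2, CuI, Et3N) gives the silylalkyne methyl (2S,3S)-7-methoxy-2-[3-methoxy-4-(pivaloyloxy)phenyl]-5-[(trimethylsilyl)ethynyl]-2,3-dihydrobenzofuran-3-carboxylate F3. Buffered fluoride gives the terminal alkyne methyl (2S,3S)-5-ethynyl-7-methoxy-2-[3-methoxy-4-(pivaloyloxy)phenyl]-2,3-dihydrobenzofuran-3-carboxylate F4. Coupling–cycloisomerisation of F4 with 8, through the alkynylphenol methyl (2S,3S)-5-[[2-hydroxy-3-methoxy-5-(3-methoxy-3-oxopropyl)phenyl]ethynyl]-7-methoxy-2-[3-methoxy-4-(pivaloyloxy)phenyl]-2,3-dihydrobenzofuran-3-carboxylate F5 (not isolated), returns to the route at 18.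

**Step 9.** The most likely failure is insufficient facial discrimination or stalled turnover (reduction to palladium metal, protodeboronation of the fairly electron-rich boronic acid), because the chromone carries a large, Lewis-basic 6-substituent and an 8-methoxy group next to O1, both beyond the simplest substrates of this reaction. Fallback: kinetic resolution in place of asymmetric catalysis. Setting out from 10 and 13, an achiral catalyst (Pd(OCOCF3)2, 2,2'-bipyridine, NH4PF6, H2O, ClCH2CH2Cl) should give the racemic flavanone, methyl 3-[7-methoxy-2-[8-methoxy-2-[3-methoxy-4-(pivaloyloxy)phenyl]-4-oxochroman-6-yl]benzofuran-5-yl]propanoate F6. Asymmetric transfer hydrogenation with RuCl(p-cymene)[(R,R)-TsDPEN] and HCO2H/Et3N is expected to reduce the (R)-ketone faster, to the cis alcohol methyl 3-[2-[(2R,4R)-4-hydroxy-8-methoxy-2-[3-methoxy-4-(pivaloyloxy)phenyl]chroman-6-yl]-7-methoxybenzofuran-5-yl]propanoate F7. The unreduced (S)-ketone is separated by chromatography, and the route is rejoined at 14.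

**Step 6.** The most likely failure is loss of the terminal alkyne by copper-mediated oxidative homocoupling, or opening of the chromone by phenoxide or amine at 70 °C, before the slower 5-endo closure is complete. Fallback: the benzofuran is made first and joined to the chromone by a biaryl-type coupling. Setting out from 8, Sonogashira coupling with ethynyltrimethylsilane gives methyl 3-[4-hydroxy-3-methoxy-5-[(trimethylsilyl)ethynyl]phenyl]propanoate F8. Bu4NF in THF at 65 °C removes the silyl group and closes the furan to methyl 3-(7-methoxybenzofuran-5-yl)propanoate F9. C–H borylation at the furan C2 ([Ir(OMe)(cod)]2, 4,4'-di-tert-butyl-2,2'-bipyridine, B2pin2) gives methyl 3-[7-methoxy-2-(4,4,5,5-tetramethyl-1,3,2-dioxaborolan-2-yl)benzofuran-5-yl]propanoate F10. Suzuki–Miyaura coupling of F10 with 4 (Pd(dppf)Cl2, K3PO4, dioxane/H2O) returns to the route at 10.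

**Step 11.** The most likely failure is deprotonation at C3 by the basic aluminium hydride before the hindered C3 ester is reduced, leading to opening of the dihydrofuran by expulsion of O1 or to epimerisation; a lesser risk is loss of the polar triol phenol in aluminium salts. Fallback: reduction and deacylation are separated. Setting out from 18, LiBH4 in THF/MeOH at 0 °C to rt, a less basic hydride, should reduce the two methyl esters to give 4-[(2S,3R)-3-(hydroxymethyl)-5-[5-(3-hydroxypropyl)-7-methoxybenzofuran-2-yl]-7-methoxy-2,3-dihydrobenzofuran-2-yl]-2-methoxyphenyl pivalate F11. K2CO3 in MeOH at rt then removes the pivalate, which is safe once no ester remains at C3, and the route is rejoined at 19.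

## Further compounds

F1 | step 10 | (2S)-6-bromo-8-methoxy-2-[3-methoxy-4-(pivaloyloxy)phenyl]chroman-4-one | COc1cc([C@@H]2CC(=O)c3cc(Br)cc(OC)c3O2)ccc1OC(=O)C(C)(C)C
F2 | step 10 | methyl (2S,3S)-5-bromo-7-methoxy-2-[3-methoxy-4-(pivaloyloxy)phenyl]-2,3-dihydrobenzofuran-3-carboxylate | COc1cc([C@H]2Oc3c(OC)cc(Br)cc3[C@@H]2C(=O)OC)ccc1OC(=O)C(C)(C)C
F3 | step 10 | methyl (2S,3S)-7-methoxy-2-[3-methoxy-4-(pivaloyloxy)phenyl]-5-[(trimethylsilyl)ethynyl]-2,3-dihydrobenzofuran-3-carboxylate | COc1cc([C@H]2Oc3c(OC)cc(C#C[Si](C)(C)C)cc3[C@@H]2C(=O)OC)ccc1OC(=O)C(C)(C)C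
F4 | step 10 | methyl (2S,3S)-5-ethynyl-7-methoxy-2-[3-methoxy-4-(pivaloyloxy)phenyl]-2,3-dihydrobenzofuran-3-carboxylate | COc1cc([C@H]2Oc3c(OC)cc(C#C)cc3[C@@H]2C(=O)OC)ccc1OC(=O)C(C)(C)C
F5 | step 10 | methyl (2S,3S)-5-[[2-hydroxy-3-methoxy-5-(3-methoxy-3-oxopropyl)phenyl]ethynyl]-7-methoxy-2-[3-methoxy-4-(pivaloyloxy)phenyl]-2,3-dihydrobenzofuran-3-carboxylate | COc1cc([C@H]2Oc3c(OC)cc(C#Cc4cc(CCC(=O)OC)cc(OC)c4O)cc3[C@@H]2C(=O)OC)ccc1OC(=O)C(C)(C)C
F6 | step 9 | racemic methyl 3-[7-methoxy-2-[8-methoxy-2-[3-methoxy-4-(pivaloyloxy)phenyl]-4-oxochroman-6-yl]benzofuran-5-yl]propanoate | COc1cc(C2CC(=O)c3cc(-c4cc5cc(CCC(=O)OC)cc(OC)c5o4)cc(OC)c3O2)ccc1OC(=O)C(C)(C)C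
F7 | step 9 | methyl 3-[2-[(2R,4R)-4-hydroxy-8-methoxy-2-[3-methoxy-4-(pivaloyloxy)phenyl]chroman-6-yl]-7-methoxybenzofuran-5-yl]propanoate (cis) | COc1cc([C@H]2C[C@@H](O)c3cc(-c4cc5cc(CCC(=O)OC)cc(OC)c5o4)cc(OC)c3O2)ccc1OC(=O)C(C)(C)C
F8 | step 6 | methyl 3-[4-hydroxy-3-methoxy-5-[(trimethylsilyl)ethynyl]phenyl]propanoate | COC(=O)CCc1cc(OC)c(O)c(C#C[Si](C)(C)C)c1
F9 | step 6 | methyl 3-(7-methoxybenzofuran-5-yl)propanoate | COC(=O)CCc1cc(OC)c2occc2c1
F10 | step 6 | methyl 3-[7-methoxy-2-(4,4,5,5-tetramethyl-1,3,2-dioxaborolan-2-yl)benzofuran-5-yl]propanoate | COC(=O)CCc1cc(OC)c2oc(B3OC(C)(C)C(C)(C)O3)cc2c1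
F11 | step 11 | 4-[(2S,3R)-3-(hydroxymethyl)-5-[5-(3-hydroxypropyl)-7-methoxybenzofuran-2-yl]-7-methoxy-2,3-dihydrobenzofuran-2-yl]-2-methoxyphenyl pivalate | COc1cc([C@H]2Oc3c(OC)cc(-c4cc5cc(CCCO)cc(OC)c5o4)cc3[C@@H]2CO)ccc1OC(=O)C(C)(C)C
A1 | alternative 1 | 2-[(2S,3R)-2-[4-(tert-butyldimethylsilyloxy)-3-methoxyphenyl]-3-[(tert-butyldimethylsilyloxy)methyl]-7-methoxy-2,3-dihydrobenzofuran-5-yl]-5-[3-(tert-butyldimethylsilyloxy)propyl]-7-methoxybenzofuran-4-ol | COc1cc([C@H]2Oc3c(OC)cc(-c4cc5c(O)c(CCCO[Si](C)(C)C(C)(C)C)cc(OC)c5o4)cc3[C@@H]2CO[Si](C)(C)C(C)(C)C)ccc1O[Si](C)(C)C(C)(C)C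
A2 | alternative 1 | pentacarbonyl[methoxy[5-[(2S,3R)-2-[4-(tert-butyldimethylsilyloxy)-3-methoxyphenyl]-3-[(tert-butyldimethylsilyloxy)methyl]-7-methoxy-2,3-dihydrobenzofuran-5-yl]furan-2-yl]methylidene]chromium | COc1cc([C@H]2Oc3c(OC)cc(-c4ccc(o4)C(OC)=[Cr](=C=O)(=C=O)(=C=O)(=C=O)=C=O)cc3[C@@H]2CO[Si](C)(C)C(C)(C)C)ccc1O[Si](C)(C)C(C)(C)C
A3 | alternative 1 | tert-butyldimethyl(pent-4-yn-1-yloxy)silane | C#CCCCO[Si](C)(C)C(C)(C)C
A4 | alternative 2 | tris-silyl ether of 19 (tert-butyldimethylsilyl on both primary alcohols, triisopropylsilyl on the phenol) | COc1cc([C@H]2Oc3c(OC)cc(-c4cc5cc(CCCO[Si](C)(C)C(C)(C)C)cc(OC)c5o4)cc3[C@@H]2CO[Si](C)(C)C(C)(C)C)ccc1O[Si](C(C)C)(C(C)C)C(C)C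
A5 | alternative 2 | 2-[2-(tert-butyldimethylsilyloxy)-1-(p-tolylsulfonyl)ethyl]-4-[5-[3-(tert-butyldimethylsilyloxy)propyl]-7-methoxybenzofuran-2-yl]-6-methoxyphenol | COc1cc(-c2cc3cc(CCCO[Si](C)(C)C(C)(C)C)cc(OC)c3o2)cc(C(CO[Si](C)(C)C(C)(C)C)S(=O)(=O)c2ccc(C)cc2)c1O
A6 | alternative 2 | 1-[3-methoxy-4-(triisopropylsilyloxy)benzyl]-trans-2,5-dimethylthiolanium trifluoromethanesulfonate (one enantiomer; this salt and its ylide A8 are drawn without their configuration) | CC1CCC(C)[S+]1Cc1ccc(O[Si](C(C)C)(C(C)C)C(C)C)c(OC)c1.[O-]S(=O)(=O)C(F)(F)F
A7 | alternative 2 | 6-[2-(tert-butyldimethylsilyloxy)ethylidene]-4-[5-[3-(tert-butyldimethylsilyloxy)propyl]-7-methoxybenzofuran-2-yl]-2-methoxycyclohexa-2,4-dien-1-one (ortho-quinone methide) | COC1=CC(c2cc3cc(CCCO[Si](C)(C)C(C)(C)C)cc(OC)c3o2)=CC(=CCO[Si](C)(C)C(C)(C)C)C1=O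
A8 | alternative 2 | trans-2,5-dimethylthiolanium [3-methoxy-4-(triisopropylsilyloxy)phenyl]methylide | CC1CCC(C)[S+]1[CH-]c1ccc(O[Si](C(C)C)(C(C)C)C(C)C)c(OC)c1
A9 | alternative 3 | tris(tert-butyldimethylsilyl) ether of 19 | COc1cc([C@H]2Oc3c(OC)cc(-c4cc5cc(CCCO[Si](C)(C)C(C)(C)C)cc(OC)c5o4)cc3[C@@H]2CO[Si](C)(C)C(C)(C)C)ccc1O[Si](C)(C)C(C)(C)C
A10 | alternative 3 | 1-[(2S,3R)-2-[4-(tert-butyldimethylsilyloxy)-3-methoxyphenyl]-3-[(tert-butyldimethylsilyloxy)methyl]-7-methoxy-2,3-dihydrobenzofuran-5-yl]ethanone | COc1cc([C@H]2Oc3c(OC)cc(C(C)=O)cc3[C@@H]2CO[Si](C)(C)C(C)(C)C)ccc1O[Si](C)(C)C(C)(C)C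
A11 | alternative 3 | 4-[3-(tert-butyldimethylsilyloxy)propyl]-2-iodo-6-methoxyphenyl trifluoromethanesulfonate | COc1cc(CCCO[Si](C)(C)C(C)(C)C)cc(I)c1OS(=O)(=O)C(F)(F)F
A12 | alternative 3 | 2-[2-[(2S,3R)-2-[4-(tert-butyldimethylsilyloxy)-3-methoxyphenyl]-3-[(tert-butyldimethylsilyloxy)methyl]-7-methoxy-2,3-dihydrobenzofuran-5-yl]-2-oxoethyl]-4-[3-(tert-butyldimethylsilyloxy)propyl]-6-methoxyphenyl trifluoromethanesulfonate | COc1cc([C@H]2Oc3c(OC)cc(C(=O)Cc4cc(CCCO[Si](C)(C)C(C)(C)C)cc(OC)c4OS(=O)(=O)C(F)(F)F)cc3[C@@H]2CO[Si](C)(C)C(C)(C)C)ccc1O[Si](C)(C)C(C)(C)C
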